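**Plan**

1. The retrosynthesis first cuts the ring olefin C1=C10. C1 carries only H and C2, and C10 carries only C9 and the formyl carbon C14, so the two carbons can be bridged by SO2 in an eleven-membered thiacycle that contracts to the ten-membered carbocycle by SO2 extrusion; the ring-cis geometry is the one this contraction and the E-enal thermodynamics favour.
2. The thiacycle is cut at S–C1 (thiolate SN2) and S–C10 (thia-Michael addition to fumaraldehyde mono-acetal, which supplies C8–C10 and C14 at the aldehyde level), then at C7–C8 (Barbier addition of a 3-(bromomethyl)butenolide).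
3. The butenolide (C6, C7, C11–C13) comes from RCM of a 2-(bromomethyl)acrylate of a dienol; the dienol comes from an enal whose C4=C5 geometry is fixed by trans-hydroalumination/iodination of mono-PMB butynediol and a B-alkyl Suzuki coupling (C3–C4).
4. Forward ring order: butenolide (step 7) → α-methylene lactone (step 9), masked as lactol methyl acetal (steps 11–12) → eleven-membered cyclic sulfide and sulfone (steps 14–15) → ten-membered carbocycle (step 16) → lactone restored (step 19).
5. Stereochemistry: C6 is set by a catalytic asymmetric Nozaki–Hiyama–Kishi vinylation; C7 and C8 are relayed from C6 in the Barbier step (anti to the C6 substituent, chair transition state), and C8 is then inverted by a Mitsunobu reaction.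

Key step: step 16

Remark (numbering and abbreviations): germacrane numbering is used throughout (C1–C10 ring carbons, C11–C13 acrylate carbons, C14 formyl carbon on C10, C15 hydroxymethyl carbon on C4). PMB = 4-methoxybenzyl, TBS = tert-butyldimethylsilyl, TMSE = 2-(trimethylsilyl)ethyl.

Remark (assumption): aldehyde 15 is racemic, so 16–25 are carried as pairs of C10 epimers, and the lactol/acetal carbon C12 of 18–28 as anomer mixtures. Both centres become sp2 later (steps 16 and 19), so the mixtures are inconsequential.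

**Route**

Step 1
Reactants: 1 but-2-yne-1,4-diol
Product: 2 4-[(4-methoxybenzyl)oxy]but-2-yn-1-ol
Conditions: NaH (1 equiv), 1 (3 equiv), THF/DMF, 0 °C; PMBCl, Bu4NI (cat.), rt
Reagents that add atoms: 4-methoxybenzyl chloride, COc1ccc(CCl)cc1
Why: Williamson etherification; the excess of the symmetrical diol should keep bis-alkylation low.

Step 2
Reactants: 2 4-[(4-methoxybenzyl)oxy]but-2-yn-1-ol
Product: 3 (2Z)-3-iodo-4-[(4-methoxybenzyl)oxy]but-2-en-1-ol
Conditions: Red-Al, THF, 0 °C → rt; then I2, THF, −78 → 0 °C
Reagents that add atoms: iodine, II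
Why: Hydroxyl-directed trans-hydroalumination of the propargylic alcohol (H to C5, Al to C4, anti) followed by iodinolysis with retention should give the Z vinyl iodide, which places C6 cis to the position that C3 will occupy.

Step 3
Reactants: 3 (2Z)-3-iodo-4-[(4-methoxybenzyl)oxy]but-2-en-1-ol; 4 allyl tert-butyldimethylsilyl ether
Product: 6 (2E)-6-(TBS-oxy)-3-[(PMB-oxy)methyl]hex-2-en-1-ol, via alkylborane 5 (not isolated)
Conditions: 4, 9-BBN-H, THF, 0 °C → rt; then 3, PdCl2(dppf) (cat.), Ph3As, Cs2CO3, DMF/H2O, rt
Reagents that add atoms: none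
Why: Anti-Markovnikov hydroboration and B-alkyl Suzuki–Miyaura coupling, which proceeds with retention at the sp2 carbon, so the new C3 chain stays cis to C6 (ring-cis C4=C5).

Step 4
Reactants: 6 (2E)-6-(TBS-oxy)-3-[(PMB-oxy)methyl]hex-2-en-1-ol
Product: 7 (2E)-6-(TBS-oxy)-3-[(PMB-oxy)methyl]hex-2-enal
Conditions: activated MnO2, CH2Cl2, rt
Reagents that add atoms: none
Why: MnO2 oxidises the primary allylic alcohol selectively and should leave the olefin geometry and both ethers untouched.

Step 5
Reactants: 7 (2E)-6-(TBS-oxy)-3-[(PMB-oxy)methyl]hex-2-enal; 8 vinyl bromide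
Product: 9 (3S,4E)-8-(TBS-oxy)-5-[(PMB-oxy)methyl]octa-1,4-dien-3-ol
Conditions: CrCl2 (cat.), chiral oxazoline–sulfonamide ligand (cat.), NiCl2·neocuproine (cat.), Mn, TMSCl, LiCl, MeCN, rt; then aq. citric acid
Reagents that add atoms: none
Why: Catalytic asymmetric Nozaki–Hiyama–Kishi vinylation (1,2-addition of the alkenylchromium to the enal); the ligand on Cr(III) differentiates the aldehyde faces, and the ligand antipode is chosen to give the 3S carbinol (C6).

Step 6
Reactants: 9 (3S,4E)-8-(TBS-oxy)-5-[(PMB-oxy)methyl]octa-1,4-dien-3-ol; 10 2-(bromomethyl)acrylic acid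
Product: 11 (3S,4E)-8-(TBS-oxy)-5-[(PMB-oxy)methyl]octa-1,4-dien-3-yl 2-(bromomethyl)acrylate
Conditions: DCC, DMAP (cat.), CH2Cl2, 0 °C
Reagents that add atoms: none
Why: Steglich esterification; no bond to the stereocentre is broken, and low temperature with catalytic DMAP should spare the allylic bromide.

Step 7
Reactants: 11 (3S,4E)-8-(TBS-oxy)-5-[(PMB-oxy)methyl]octa-1,4-dien-3-yl 2-(bromomethyl)acrylate
Product: 12 (5R)-3-(bromomethyl)-5-[(1E)-5-(TBS-oxy)-2-[(PMB-oxy)methyl]pent-1-en-1-yl]furan-2(5H)-one
Conditions: Hoveyda–Grubbs II catalyst (cat.), toluene, 80 °C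
Reagents that add atoms: none
Why: Ring-closing metathesis between the acrylate and the monosubstituted vinyl group gives the butenolide with loss of ethene; the trisubstituted C4=C5 olefin is a poor metathesis partner and should remain a spectator.

Step 8
Reactants: 13 2-(trimethylsilyl)ethanethiol; 14 (E)-4,4-dimethoxybut-2-enal
Product: 15 rac-4,4-dimethoxy-3-(TMSE-sulfanyl)butanal
Conditions: Et3N (cat.), CH2Cl2, 0 °C
Reagents that add atoms: none
Why: Thia-Michael addition; the thiol adds β to the aldehyde (the stronger acceptor), which puts sulfur on C10 next to the masked C14 aldehyde.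

Step 9
Reactants: 12 (5R)-3-(bromomethyl)-5-[(1E)-5-(TBS-oxy)-2-[(PMB-oxy)methyl]pent-1-en-1-yl]furan-2(5H)-one; 15 rac-4,4-dimethoxy-3-(TMSE-sulfanyl)butanal
Product: 16 (4R,5R)-4-[(1S)-1-hydroxy-4,4-dimethoxy-3-(TMSE-sulfanyl)butyl]-3-methylidene-5-[(1E)-5-(TBS-oxy)-2-[(PMB-oxy)methyl]pent-1-en-1-yl]oxolan-2-one
Conditions: Zn dust, THF/sat. aq. NH4Cl, 0 °C → rt
Reagents that add atoms: none
Why: Barbier allylation with γ-attack (SE2′) of the butenolide-derived allylzinc creates the α-methylene lactone and the C7–C8 bond; C7 is set by approach of the aldehyde anti to the C6 alkenyl group (trans lactone), and C8 by a Zimmerman–Traxler chair with the ring-locked E-type allylzinc and an equatorial aldehyde residue, which should give the 8S carbinol.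

Step 10
Reactants: 16 (6R,7R,8S)-hydroxy lactone from step 9
Product: 17 (4R,5R)-4-[(1R)-1-(benzoyloxy)-4,4-dimethoxy-3-(TMSE-sulfanyl)butyl]-3-methylidene-5-[(1E)-5-(TBS-oxy)-2-[(PMB-oxy)methyl]pent-1-en-1-yl]oxolan-2-one
Conditions: PhCO2H, PPh3, DIAD, toluene, 0 °C → rt
Reagents that add atoms: benzoic acid, O=C(O)c1ccccc1
Why: Mitsunobu esterification proceeds by SN2 displacement of the oxyphosphonium and should invert C8 to the 8R configuration of the target.

Step 11
Reactants: 17 (6R,7R,8R)-benzoate lactone from step 10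
Product: 18 (4R,5R)-4-[(1R)-1-hydroxy-4,4-dimethoxy-3-(TMSE-sulfanyl)butyl]-3-methylidene-5-[(1E)-5-(TBS-oxy)-2-[(PMB-oxy)methyl]pent-1-en-1-yl]oxolan-2-ol
Conditions: DIBAL-H (4 equiv), CH2Cl2, −78 °C; aq. Rochelle salt
Reagents that add atoms: none
Why: DIBAL reduction stops at the lactol because the cyclic aluminium hemiacetal is stable at −78 °C, while the benzoate is cleaved reductively in the same operation; this removes the Michael acceptor before thiolate and strong base are used.

Step 12
Reactants: 18 (6R,7R,8R)-lactol from step 11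
Product: 19 (1R)-1-[(2R,3R)-5-methoxy-4-methylidene-2-[(1E)-5-hydroxy-2-[(PMB-oxy)methyl]pent-1-en-1-yl]oxolan-3-yl]-4,4-dimethoxy-3-(TMSE-sulfanyl)butan-1-ol
Conditions: CSA (cat.), MeOH, 0 °C → rt
Reagents that add atoms: methanol, CO
Why: Acid-catalysed acetalisation through the allylic oxocarbenium ion fixes C12 as the methyl acetal, and the same acid methanolysis removes the primary TBS ether; the O6-linked furanoside should prevail because the alternative O8-linked ring would be cis-2,3-disubstituted.

Step 13
Reactants: 19 (6R,7R,8R)-acetal diol from step 12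
Product: 20 C1 methanesulfonate of 19 (C8–OH free)
Conditions: MsCl (1.05 equiv), Et3N, CH2Cl2, −30 °C
Reagents that add atoms: methanesulfonyl chloride, CS(Cl)(=O)=O
Why: Sulfonylation should take place at the unhindered primary C1 hydroxyl in preference to the secondary C8 hydroxyl flanked by the branched C7.

Step 14
Reactants: 20 C1 mesylate from step 13
Product: 22 eleven-membered cyclic sulfide (6R,7R,8R; S links C1 and C10), via thiolate 21 (not isolated)
Conditions: TBAF, 4 Å MS, THF, high dilution (syringe pump), rt → 45 °C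
Reagents that add atoms: none
Why: Fluoride-induced fragmentation of the 2-silylethyl sulfide releases the C10 thiolate, which closes the ring by intramolecular SN2 at the primary mesylate; the ring-cis C4=C5 olefin and the trans-fused oxolane pre-turn the chain, and a C–S closure is the least strained way to make a medium ring here.

Step 15
Reactants: 22 eleven-membered cyclic sulfide from step 14
Product: 23 eleven-membered cyclic sulfone (6R,7R,8R)
Conditions: (NH4)6Mo7O24·4H2O (cat.), 30% aq. H2O2, MeOH, 0 °C → rt
Reagents that add atoms: hydrogen peroxide, OO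
Why: Molybdate-catalysed peroxide oxidation takes sulfides to sulfones chemoselectively in the presence of tri- and 1,1-disubstituted olefins, and methanol as solvent keeps both methyl acetals intact.

Step 16
Reactants: 23 eleven-membered cyclic sulfone from step 15
Product: 26 ten-membered carbocycle (6R,7R,8R) with ring-cis C1=C10 bearing CH(OMe)2 on C10, via bromosulfone 24 (not isolated), via episulfone 25 (not isolated)
Conditions: CBr2F2, KOH/Al2O3, t-BuOH/CH2Cl2, 5 °C → rt
Reagents that add atoms: none
Why: Ramberg–Bäcklund ring contraction in its one-pot halogenative form: KOH deprotonates an α-sulfonyl C–H, CBr2F2 brominates the anion (24 is drawn with Br on the less hindered C1), the other α-carbanion displaces bromide in a 1,3-elimination to episulfone 25, and 25 loses SO2 stereospecifically. The closest precedent is the Ramberg–Bäcklund contraction of ten- and eleven-membered cyclic sulfones to nine- and ten-membered cycloalkenes, including trisubstituted olefins and sulfones with β-alkoxy groups. The ten-membered ring is closed by a 3-exo-tet attack of one sulfone α-carbon on the other (C1–C10 bond), so the ring shrinks from eleven to ten atoms, and either site of bromination leads to the same episulfone. No stereocentre is created, and C6, C7 and C8 are remote from both carbanions and not epimerisable under these conditions. The step needs the ring-cis olefin and must avoid E1cB loss of methoxide from the C10 anion: hydroxide-mediated 1,3-elimination favours the cis-episulfone, any ring-trans isomer can still be equilibrated to the E-enal in step 18, C1 has no β-leaving group, and the acetal methoxide on the C10 side is a poor one.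

Step 17
Reactants: 26 ten-membered carbocyclic alcohol from step 16
Product: 27 8-O-isovalerate of 26
Conditions: isovaleric anhydride, Et3N, DMAP (cat.), CH2Cl2, 0 °C → rt
Reagents that add atoms: 3-methylbutanoic anhydride, CC(C)CC(=O)OC(=O)CC(C)C
Why: DMAP-catalysed acylation of the only free hydroxyl with retention at C8; both acetals are stable to these conditions.

Step 18
Reactants: 27 bis-acetal isovalerate from step 17
Product: 28 enal lactol (C14 aldehyde; C12 lactol; 15-O-PMB; 8-O-isovalerate)
Conditions: 1 M aq. HCl/THF, 0 °C → rt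
Reagents that add atoms: water, O
Why: Acid hydrolysis of the α,β-unsaturated dimethyl acetal and of the allylic lactol acetal; the conjugated aldehyde should settle in the thermodynamically preferred E geometry (CHO trans to C2, ring-cis), and only O6 can close the lactol because O8 is acylated.

Step 19
Reactants: 28 enal lactol from step 18
Product: 29 15-O-PMB ether of the target
Conditions: activated MnO2, CH2Cl2, rt
Reagents that add atoms: none
Why: MnO2 oxidises the allylic lactol to the α-methylene-γ-butyrolactone, while the enal, the PMB ether and the ester are inert to it.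

Step 20
Reactants: 29 15-O-PMB ether of the target
Product: 30 CNP0345200.3 (target)
Conditions: DDQ, CH2Cl2/pH 7 buffer, 0 °C
Reagents that add atoms: none
Why: Oxidative cleavage of the PMB ether by DDQ under neutral conditions should free the C15 hydroxyl without touching the enal, the α-methylene lactone or the ester.

**Compound list**

1 | but-2-yne-1,4-diol | OCC#CCO | starting material
2 | 4-[(4-methoxybenzyl)oxy]but-2-yn-1-ol | OCC#CCOCc1ccc(OC)cc1 | intermediate
3 | (2Z)-3-iodo-4-[(4-methoxybenzyl)oxy]but-2-en-1-ol | OC/C=C(/COCc1ccc(OC)cc1)I | intermediate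
4 | allyl tert-butyldimethylsilyl ether | C=CCO[Si](C)(C)C(C)(C)C | starting material
5 | 9-[3-(TBS-oxy)propyl]-9-borabicyclo[3.3.1]nonane | CC(C)(C)[Si](C)(C)OCCCB1C2CCCC1CCC2 | intermediate
6 | (2E)-6-(TBS-oxy)-3-[(PMB-oxy)methyl]hex-2-en-1-ol | OC/C=C(/COCc1ccc(OC)cc1)CCCO[Si](C)(C)C(C)(C)C | intermediate
7 | (2E)-6-(TBS-oxy)-3-[(PMB-oxy)methyl]hex-2-enal | O=C/C=C(/COCc1ccc(OC)cc1)CCCO[Si](C)(C)C(C)(C)C | intermediate
8 | vinyl bromide | C=CBr | starting material
9 | (3S,4E)-8-(TBS-oxy)-5-[(PMB-oxy)methyl]octa-1,4-dien-3-ol | C=C[C@H](O)/C=C(/COCc1ccc(OC)cc1)CCCO[Si](C)(C)C(C)(C)C | intermediate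
10 | 2-(bromomethyl)acrylic acid | C=C(CBr)C(=O)O | starting material
11 | (3S,4E)-8-(TBS-oxy)-5-[(PMB-oxy)methyl]octa-1,4-dien-3-yl 2-(bromomethyl)acrylate | C=C[C@H](OC(=O)C(=C)CBr)/C=C(/COCc1ccc(OC)cc1)CCCO[Si](C)(C)C(C)(C)C | intermediate
12 | (5R)-3-(bromomethyl)-5-[(1E)-5-(TBS-oxy)-2-[(PMB-oxy)methyl]pent-1-en-1-yl]furan-2(5H)-one | O=C1O[C@H](/C=C(/COCc2ccc(OC)cc2)CCCO[Si](C)(C)C(C)(C)C)C=C1CBr | intermediate
13 | 2-(trimethylsilyl)ethanethiol | C[Si](C)(C)CCS | starting material
14 | (E)-4,4-dimethoxybut-2-enal | COC(OC)/C=C/C=O | starting material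
15 | rac-4,4-dimethoxy-3-(TMSE-sulfanyl)butanal | COC(OC)C(SCC[Si](C)(C)C)CC=O | intermediate
16 | (6R,7R,8S)-hydroxy α-methylene lactone (Barbier adduct; C10 epimers) | C=C1C(=O)O[C@H](/C=C(/COCc2ccc(OC)cc2)CCCO[Si](C)(C)C(C)(C)C)[C@H]1[C@@H](O)CC(SCC[Si](C)(C)C)C(OC)OC | intermediate
17 | (6R,7R,8R)-8-O-benzoyl α-methylene lactone | C=C1C(=O)O[C@H](/C=C(/COCc2ccc(OC)cc2)CCCO[Si](C)(C)C(C)(C)C)[C@H]1[C@H](OC(=O)c1ccccc1)CC(SCC[Si](C)(C)C)C(OC)OC | intermediate
18 | (6R,7R,8R)-lactol with free 8-OH (anomers) | C=C1C(O)O[C@H](/C=C(/COCc2ccc(OC)cc2)CCCO[Si](C)(C)C(C)(C)C)[C@H]1[C@H](O)CC(SCC[Si](C)(C)C)C(OC)OC | intermediate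
19 | (6R,7R,8R)-lactol methyl acetal with C1–OH and C8–OH free | C=C1C(OC)O[C@H](/C=C(/COCc2ccc(OC)cc2)CCCO)[C@H]1[C@H](O)CC(SCC[Si](C)(C)C)C(OC)OC | intermediate
20 | C1 methanesulfonate of 19 | C=C1C(OC)O[C@H](/C=C(/COCc2ccc(OC)cc2)CCCOS(C)(=O)=O)[C@H]1[C@H](O)CC(SCC[Si](C)(C)C)C(OC)OC | intermediate
21 | tetrabutylammonium C10 thiolate of 20 | C=C1C(OC)O[C@H](/C=C(/COCc2ccc(OC)cc2)CCCOS(C)(=O)=O)[C@H]1[C@H](O)CC([S-])C(OC)OC.CCCC[N+](CCCC)(CCCC)CCCC | intermediate
22 | eleven-membered cyclic sulfide (6R,7R,8R): S links C1 and C10; C10 bears CH(OMe)2; C4=C5 ring-cis with CH2OPMB; O6/C7 trans-fused 2-methoxy-3-methylideneoxolane; free 8-OH | C=C1C(OC)O[C@@H]2/C=C(/COCc3ccc(OC)cc3)CCCSC(C(OC)OC)C[C@@H](O)[C@@H]12 | intermediate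
23 | eleven-membered cyclic sulfone (S,S-dioxide of 22) | C=C1C(OC)O[C@@H]2/C=C(/COCc3ccc(OC)cc3)CCCS(=O)(=O)C(C(OC)OC)C[C@@H](O)[C@@H]12 | intermediate
24 | α-bromo sulfone (Br on C1) | C=C1C(OC)O[C@@H]2/C=C(/COCc3ccc(OC)cc3)CCC(Br)S(=O)(=O)C(C(OC)OC)C[C@@H](O)[C@@H]12 | intermediate
25 | episulfone (thiirane 1,1-dioxide across C1–C10) | C=C1C(OC)O[C@@H]2/C=C(/COCc3ccc(OC)cc3)CCC4C(C(OC)OC)(C[C@@H](O)[C@@H]12)S4(=O)=O | intermediate
26 | ten-membered carbocycle (6R,7R,8R): ring-cis C1=C10 with CH(OMe)2 on C10; ring-cis C4=C5 with CH2OPMB; lactol methyl acetal; free 8-OH | C=C1C(OC)O[C@@H]2/C=C(/COCc3ccc(OC)cc3)CC/C=C(/C(OC)OC)C[C@@H](O)[C@@H]12 | intermediate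
27 | 8-O-isovalerate of 26 | C=C1C(OC)O[C@@H]2/C=C(/COCc3ccc(OC)cc3)CC/C=C(/C(OC)OC)C[C@@H](OC(=O)CC(C)C)[C@@H]12 | intermediate
28 | enal lactol (C14 aldehyde; C12 lactol; 15-O-PMB; 8-O-isovalerate) | C=C1C(O)O[C@@H]2/C=C(/COCc3ccc(OC)cc3)CC/C=C(/C=O)C[C@@H](OC(=O)CC(C)C)[C@@H]12 | intermediate
29 | 15-O-PMB ether of the target | C=C1C(=O)O[C@@H]2/C=C(/COCc3ccc(OC)cc3)CC/C=C(/C=O)C[C@@H](OC(=O)CC(C)C)[C@@H]12 | intermediate
30 | CNP0345200.3 | C=C1C(=O)O[C@@H]2/C=C(/CO)CC/C=C(/C=O)C[C@@H](OC(=O)CC(C)C)[C@@H]12 | target

**Step count and risks**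

Total steps: 20. Longest linear sequence: 19 (steps 1–7 and 9–20; step 8 is the side branch).

Steps most likely to fail:

1. Step 16 (ring contraction). The secondary carbon C1 may be brominated a second time, or the C10 carbanion may expel methoxide from the neighbouring acetal (E1cB), before the hindered 1,3-elimination closes the episulfone. Part of the material may also emerge as the ring-trans olefin, which step 18 can still correct by enal equilibration. Fallback: halogenation and contraction are separated, so that no halogen source, hydroxide or carbene is present when the ring closes. Sulfone 23 is treated with LiHMDS (2.2 equiv, THF, −78 °C; C8 alkoxide plus the kinetically formed C1 carbanion) and then hexachloroethane, which should give the isolable mono-α-chloro sulfone F1. Exposure of this to KOt-Bu in THF (−78 → 0 °C) effects the classical two-stage Ramberg–Bäcklund contraction and returns to 26.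

2. Step 14 (macrocyclisation). Fluoride-induced release of the hindered secondary thiolate from the silylethyl sulfide may be slow and the medium-ring closure slower still, so that intermolecular S-alkylation and fluoride displacement of the mesylate take over. Fallback: the ring is closed at the sulfone oxidation level through a sulfinate. Mesylate 20 is first oxidised (ammonium molybdate, H2O2, MeOH) to the acyclic TMSE sulfone mesylate F2. β-Silylethyl sulfones fragment with fluoride far more readily than the sulfides, so TBAF with catalytic Bu4NI in THF at high dilution should give the tetrabutylammonium sulfinate F3, whose intramolecular S-alkylation at the primary mesylate leads directly to cyclic sulfone 23.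

3. Step 10 (inversion at C8). The oxyphosphonium may undergo E2 elimination toward C7 (allylic and γ to the lactone carbonyl) instead of SN2, or the Barbier step may not have delivered the 8S alcohol cleanly. Fallback: C8 is set by oxidation and reagent-controlled reduction, independent of both. Alcohol 16 is oxidised with Dess–Martin periodinane (NaHCO3, CH2Cl2, 0 °C) to the C8 ketone F4. Reduction with (S)-Me-CBS/catecholborane (toluene, −78 °C), with the branched C7 side acting as the large group, should give the (8R)-hydroxy α-methylene lactone F5, which is reduced with DIBAL-H under the conditions of step 11 to rejoin the route at 18.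

Further compounds
F1 | step 16 | mono-α-chloro sulfone (Cl on C1) of 23 | C=C1C(OC)O[C@@H]2/C=C(/COCc3ccc(OC)cc3)CCC(Cl)S(=O)(=O)C(C(OC)OC)C[C@@H](O)[C@@H]12
F2 | step 14 | acyclic TMSE sulfone mesylate (S,S-dioxide of 20) | C=C1C(OC)O[C@H](/C=C(/COCc2ccc(OC)cc2)CCCOS(C)(=O)=O)[C@H]1[C@H](O)CC(S(=O)(=O)CC[Si](C)(C)C)C(OC)OC
F3 | step 14 | tetrabutylammonium C10 sulfinate of the mesylate | C=C1C(OC)O[C@H](/C=C(/COCc2ccc(OC)cc2)CCCOS(C)(=O)=O)[C@H]1[C@H](O)CC(S(=O)[O-])C(OC)OC.CCCC[N+](CCCC)(CCCC)CCCC
F4 | step 10 | C8 ketone of 16 | C=C1C(=O)O[C@H](/C=C(/COCc2ccc(OC)cc2)CCCO[Si](C)(C)C(C)(C)C)[C@H]1C(=O)CC(SCC[Si](C)(C)C)C(OC)OC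
F5 | step 10 | (6R,7R,8R)-hydroxy α-methylene lactone (C8 epimer of 16) | C=C1C(=O)O[C@H](/C=C(/COCc2ccc(OC)cc2)CCCO[Si](C)(C)C(C)(C)C)[C@H]1[C@H](O)CC(SCC[Si](C)(C)C)C(OC)OC
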